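At 40 °C time acts on substrate by a fixed ratio: Tuesday's readings give it a half-life near 2.96 min, so I take its fraction of the charge to follow one curve whatever the charge. The gap between substrate lost and target formed I call intermediate, and I take target to come from it, using reagent one for one.

the same everywhere: free catalyst 26 µM; second catalyst 1.3 mM

| charge | substrate | reagent | temperature | remark | time |
|---|---|---|---|---|---|
| Sunday's | 0.042 M | 0.053 M | 25 °C | run made earlier |  |
| Tuesday's | 0.12 M | 0.053 M | 40 °C | run made earlier |  |
| noon | 0.15 M | 0.0530 M | 40 °C |  | 15 min |
| dawn | 0.053 M | 0.0530 M | 40 °C |  | 8.0 min |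

| run | time / min | target / % | substrate / % |
|---|---|---|---|
| Sunday's | 1.33 | 0.7 | 87.3 |
| Sunday's | 3.00 | 2.6 | 74.0 |
| Sunday's | 5.00 | 6.7 | 60.4 |
| Sunday's | 8.00 | 13.6 | 44.4 |
| Sunday's | 15.0 | 30.6 | 21.5 |
| Tuesday's | 0.667 | 0.3 | 85.1 |
| Tuesday's | 1.33 | 2.6 | 72.9 |
| Tuesday's | 2.50 | 8.3 | 55.7 |
| Tuesday's | 4.00 | 15.3 | 39.6 |
| Tuesday's | 8.00 | 27.9 | 15.3 |

(readings scatter by 0.3 percentage points)



1. the winner by amount of target, in percent of the substrate charged; "neither" if no more than 2 percentage points parts them (noon / dawn / neither)
2. how much target is there at the end, in percent of the substrate charged: noon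
3. how much target is there at the end, in percent of the substrate charged: dawn

My reckoning starts from the ceiling, reagent charge over substrate charge: 44.2% on Tuesday, 100% at dawn, and 35.3% at noon, where reagent is the limiting reagent. If target's rate goes with intermediate and with the fraction of reagent left, the reagent left is the exponential of minus drive over ceiling. The drive is the running sum of target made per fraction of reagent then left. Tuesday's readings give it as 9.19% at 2.50 min, 18.8% at 4.00 min and 44.1% at 8.00 min.

I assume the drive does not depend on the charges. Dawn stops at that last time, so its target is 35.7%. Noon needs the drive at 15 min, and running the last slope, 0.0633 min⁻¹, straight on gives 88.4% and target 32.4%.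

That straight line is the weak link: per mean intermediate, the slope fell to 0.788 of its value in the stretch before. Applying that factor, and leaving aside any further rise of intermediate, gives a drive of 79.1% and target 31.6%. The two figures stand apart by more than the margin, with dawn ahead.

The forecast says dawn, with 30.5% at noon and 39% at dawn: “Dawn wins, though concentration and temperature were confounded between the runs.”

The flasks give 30.0% at noon and 36.2% at dawn, so dawn wins.

    substrate + free catalyst → free catalyst + intermediate (k = 150 L mol⁻¹ s⁻¹, Ea = 43.0 kJ mol⁻¹)
    reagent + second catalyst + intermediate → second catalyst + target (k = 40.0 L² mol⁻² s⁻¹, Ea = 45.0 kJ mol⁻¹)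
    second catalyst + target → spent catalyst (k = 0.0570 L mol⁻¹ s⁻¹, Ea = 68.0 kJ mol⁻¹)
    (constants at 40 °C)

At noon, target's half-life by the step into spent catalyst is 160 min at 2.84 min, longer than the 15 min of the run. At noon, reagent's half-life by the step into target is 4.0 min at that moment, shorter than the run, and 13% of it stands at the end. At dawn, the 63.3% of reagent left reads back to a drive of 45.7%, against the 44.1% carried from Tuesday's. For a neighbour of noon with more reagent, a ceiling of 86.7%, the drive 79.1% reckons target at 51.9%, and that flask holds 53.4%.

The data stem from a simulated flask from invented constants; the scatter is artificial.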